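The readings come from a simulation from invented constants; the scatter is artificial.

The free catalyst in the teal flask, charged at 0.05 mol%, is the subject here, and you want to know what more of it buys at 30% conversion.

common to all: free catalyst 0.05 mol%
- teal: substrate 0.30 M; coupling partner 1.5 equiv; the very flask that is asked about, followed so far
- blue: substrate 0.45 M; coupling partner 1.5 equiv; run made earlier
- flask: substrate 0.30 M; coupling partner 1.50 equiv

| run | time / min | product / % | substrate / % |
|---|---|---|---|
| teal | 2.00 | 2.2 | 98.3 |
| teal | 4.00 | 4.0 | 95.3 |
| teal | 8.00 | 8.1 | 91.5 |
| teal | 12.0 | 10.7 | 89.6 |
| teal | 25.0 | 19.6 | 81.8 |
| blue | 4.00 | 6.1 | 93.6 |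
| blue | 8.00 | 10.9 | 88.8 |
| blue | 12.0 | 15.1 | 84.6 |
| blue | 15.0 | 17.6 | 82.8 |
| blue | 20.0 | 19.8 | 80.1 |

(each reading ± 0.5 percentage points)

- factor on the rate of making product when 30% of the substrate are converted if free catalyst is charged twice over
- factor on the rate when 30% of the substrate are converted if free catalyst is charged at 0.5 mol% instead

- the analysis behind the earlier runs scatters by 0.5 percentage points, standard deviation

Read the slowing first. Over its last stretch the teal run makes product at 68.5% of its opening rate, with 81.8% of its substrate still there at the end. The blue run falls to 38.5%. I therefore read lost rate as lost catalyst, in proportion to product made. Dividing the product made by the middle of that stretch by the loading and the lost share gives 961 for teal and 568 for blue. I carry their mean, 764, a reading from scattered points, as the turnover number, the turnovers one catalyst makes before it is lost.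

Reaching the mark at this loading takes 600 turnovers, so the one number for this flask is the share of that life used, 0.785. The zero of the scale is a rate proportional to charge, with factors 2 and 10.0. But a larger charge also arrives with less of its life used, so I expect 5.65 and 42.9. One number is barely enough: the teal life by itself gives 3.66 for doubling, and the blue life lies below the turnovers needed.

The forecast differs from my reckoning: it says 1.9 and 8.5, reasoning: “Binding by excess product leaves free catalyst proportional to charge, so I expect near-linear scaling”.

The flask gives 5.93 and 45.3.

    substrate + catalyst intermediate B ⇌ catalyst intermediate C (K = 100 /M, k = 139 /M/min)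
    catalyst intermediate C ⇌ free catalyst + product (K = 0.440 M, k = 615 /min)
    coupling partner + free catalyst → catalyst intermediate A (k = 133 /M/min)
    catalyst intermediate A → catalyst intermediate B (k = 3000 /min)
    substrate + catalyst intermediate B → spent catalyst (k = 0.184 /M/min)

Catalyst intermediate B has two ways forward with substrate: in the flask at 15.6 min substrate enters the step to catalyst intermediate C 760 times as fast as the step to spent catalyst, counting the forward rate of that reversible step alone. Carried to a flask charged at 0.5 mol%, the mark takes 60.0 turnovers, or 7.85% of the carried life of 764, and at the same conversion that flask holds 7.97% of its catalyst as spent catalyst.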